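**Strategy**

The target is an unsymmetrical dimer of two 2-hydroxy-3-methyl-6-(2-arylethyl)-1,4-benzoquinones joined C5 to C5', and the route rests on cutting this bond between the two quinone rings. Each ring descends from a 3,5-dimethoxy-4-methylbibenzyl, whose two equivalent ring C–H sites become C5 and the C1 carbonyl. The key step exploits that C5 is the only unsubstituted carbon of quinone ring B and the β-carbon of its C1 enone, hence electrophilic, while the same carbon of the unoxidised dimethoxyarene ring A is nucleophilic. A biomimetic acid-catalysed conjugate arylation therefore unites the phenylethyl methoxyquinone 11 with the (2-methoxyphenyl)ethyl dimethoxyarene 5 in one operation; one oxidation and one hydrolysis then finish the synthesis.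

Key step: step 6

Remark on the chemistry: the target SMILES carries no stereodescriptor, so the hindered C5–C5' axis is taken as configurationally unspecified and no stereocontrol is planned. Ring A is the ring that carries the 2-(2-methoxyphenyl)ethyl chain, ring B the ring that carries the 2-phenylethyl chain. Compounds 1, 2 and 6 are taken as commercially available.

**Route**

Step 1
Reactants: 1 3,5-dimethoxy-4-methylbenzaldehyde; 2 (2-methoxybenzyl)triphenylphosphonium chloride
Product: 4 1,3-dimethoxy-5-[2-(2-methoxyphenyl)ethenyl]-2-methylbenzene (E/Z mixture), via phosphorus ylide 3 (not isolated)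
Conditions: 2, KOtBu, THF, 0 °C; then 1, 0 °C to rt
Reagents that add atoms: (2-methoxybenzyl)triphenylphosphonium chloride (2), COc1ccccc1C[P+](c1ccccc1)(c1ccccc1)c1ccccc1.[Cl-]
Why: Wittig olefination of the non-enolisable aldehyde 1 with the semi-stabilised ylide 3 should give the stilbene as an E/Z mixture, which is of no consequence because the double bond is hydrogenated in step 2.

Step 2
Reactants: 4 1,3-dimethoxy-5-[2-(2-methoxyphenyl)ethenyl]-2-methylbenzene
Product: 5 1,3-dimethoxy-5-[2-(2-methoxyphenyl)ethyl]-2-methylbenzene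
Conditions: H2 (1 atm), 10% Pd/C, EtOAc, rt
Reagents that add atoms: none
Why: Heterogeneous catalytic hydrogenation over Pd/C should saturate the stilbene double bond of both geometric isomers while the aryl methyl ethers and the arene rings stay untouched, and no stereocentre arises.

Step 3
Reactants: 1 3,5-dimethoxy-4-methylbenzaldehyde; 6 benzyltriphenylphosphonium chloride
Product: 8 1,3-dimethoxy-2-methyl-5-(2-phenylethenyl)benzene (E/Z mixture), via phosphorus ylide 7 (not isolated)
Conditions: 6, KOtBu, THF, 0 °C; then 1, 0 °C to rt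
Reagents that add atoms: benzyltriphenylphosphonium chloride (6), c1ccccc1C[P+](c1ccccc1)(c1ccccc1)c1ccccc1.[Cl-]
Why: Wittig olefination as in step 1 should give the stilbene as an E/Z mixture that converges on hydrogenation in step 4.

Step 4
Reactants: 8 1,3-dimethoxy-2-methyl-5-(2-phenylethenyl)benzene
Product: 9 1,3-dimethoxy-2-methyl-5-(2-phenylethyl)benzene
Conditions: H2 (1 atm), 10% Pd/C, EtOAc, rt
Reagents that add atoms: none
Why: Catalytic hydrogenation of the stilbene double bond as in step 2 should give the symmetric bibenzyl without touching the methyl ethers.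

Step 5
Reactants: 9 1,3-dimethoxy-2-methyl-5-(2-phenylethyl)benzene
Product: 11 2-methoxy-3-methyl-6-(2-phenylethyl)cyclohexa-2,5-diene-1,4-dione, via p-methoxyphenol 10 (not isolated)
Conditions: CH3ReO3 (5 mol %), 35% aq. H2O2, AcOH, 40 °C
Reagents that add atoms: hydrogen peroxide, OO
Why: Methyltrioxorhenium-catalysed peroxide oxidation of a methoxyarene to a p-quinone (the reaction type that turns 3,4,5-trimethoxytoluene into its dimethoxyquinone) should hydroxylate one of the two equivalent ring C-H positions, each ortho to one methoxy group and para to the other, to give p-methoxyphenol 10 and oxidise it further with loss of methanol, so that the symmetry of 9 allows only one quinone regioisomer and the unactivated phenyl ring is left alone.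

Step 6
Reactants: 11 2-methoxy-3-methyl-6-(2-phenylethyl)cyclohexa-2,5-diene-1,4-dione; 5 1,3-dimethoxy-5-[2-(2-methoxyphenyl)ethyl]-2-methylbenzene
Product: 12 5-{2,4-dimethoxy-3-methyl-6-[2-(2-methoxyphenyl)ethyl]phenyl}-2-methoxy-3-methyl-6-(2-phenylethyl)benzene-1,4-diol
Conditions: Sc(OSO2CF3)3 (10 mol %), 5 (1.5 equiv), CH2Cl2/(CF3)2CHOH 4:1, 0 °C to rt, Ar
Reagents that add atoms: none
Why: Sc(OSO2CF3)3 in the hydrogen-bond-donating solvent should activate the C1 carbonyl of 11 (chelated through the neighbouring 2-methoxy oxygen), so that a ring C-H carbon of arene 5 (ortho to one methoxy group, para to the other) attacks the unsubstituted C5 of the quinone, and loss of a proton from the arenium ion followed by enolisation gives hydroquinone 12. The closest known reaction type is the acid-catalysed Friedel-Crafts conjugate arylation (hydroarylation) of quinones with electron-rich arenes, which here copies the presumed biosynthetic union of an oxidised and an unoxidised monomer. No ring is closed and no stereocentre is set; the hindered biaryl axis forms without control, in line with the remark above. The step needs cross-coupling over homo-coupling, which the fixed roles should secure: only 11 is an electrophile, and 5, lacking a para-dioxygen pattern, cannot be turned into a quinone by 11. Site selectivity follows from the substrates, since C5 is the only unsubstituted carbon of 11, the two reactive C-H positions of 5 are equivalent by symmetry and the anisole ring with its single methoxy group is far less nucleophilic; the excess of 5 should suppress a second arylation and the homo-coupling of any hydroquinone of 11 formed by redox exchange with 12. Any 12 that 11 oxidises to its quinone 13 converges in step 7.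

Step 7
Reactants: 12 5-{2,4-dimethoxy-3-methyl-6-[2-(2-methoxyphenyl)ethyl]phenyl}-2-methoxy-3-methyl-6-(2-phenylethyl)benzene-1,4-diol
Product: 15 2-methoxy-5-[4-methoxy-5-methyl-3,6-dioxo-2-(2-phenylethyl)cyclohexa-1,4-dien-1-yl]-3-methyl-6-[2-(2-methoxyphenyl)ethyl]cyclohexa-2,5-diene-1,4-dione, via arylquinone 13 (not isolated), via hydroxylated arylquinone 14 (not isolated)
Conditions: CH3ReO3 (5 mol %), 35% aq. H2O2, AcOH, rt to 40 °C
Reagents that add atoms: hydrogen peroxide, OO
Why: The same rhenium-catalysed peroxide oxidation should first dehydrogenate the hydroquinone ring B to quinone 13, then hydroxylate the only remaining C-H of ring A (ortho to one methoxy group, para to the other) to p-methoxyphenol 14 and oxidise it with loss of methanol to the second quinone ring, the singly methoxylated anisole ring being much less activated toward the electrophilic oxidant.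

Step 8
Reactants: 15 2-methoxy-5-[4-methoxy-5-methyl-3,6-dioxo-2-(2-phenylethyl)cyclohexa-1,4-dien-1-yl]-3-methyl-6-[2-(2-methoxyphenyl)ethyl]cyclohexa-2,5-diene-1,4-dione
Product: 17 2-hydroxy-5-[4-hydroxy-5-methyl-3,6-dioxo-2-(2-phenylethyl)cyclohexa-1,4-dien-1-yl]-3-methyl-6-[2-(2-methoxyphenyl)ethyl]cyclohexa-2,5-diene-1,4-dione (target CNP0202346.0), via disodium salt 16 (not isolated)
Conditions: 2 M aq. NaOH, MeOH/THF, 0 °C to rt, Ar; then 1 M HCl
Reagents that add atoms: sodium hydroxide, [Na+].[OH-]
Why: Addition-elimination hydrolysis (vinylogous ester saponification) of the two 2-methoxyquinone units by hydroxide should give the bis(hydroxyquinone) salt 16 and, after acidification, the target, while the ordinary aryl methyl ether on the side chain is no vinylogous ester and stays intact.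

**Compound list**

1 | 3,5-dimethoxy-4-methylbenzaldehyde | COc1cc(C=O)cc(OC)c1C | starting material
2 | (2-methoxybenzyl)triphenylphosphonium chloride | COc1ccccc1C[P+](c1ccccc1)(c1ccccc1)c1ccccc1.[Cl-] | starting material
3 | (2-methoxybenzylidene)triphenylphosphorane | COc1ccccc1C=P(c1ccccc1)(c1ccccc1)c1ccccc1 | intermediate (not isolated)
4 | 1,3-dimethoxy-5-[2-(2-methoxyphenyl)ethenyl]-2-methylbenzene (E/Z mixture) | COc1ccccc1C=Cc1cc(OC)c(C)c(OC)c1 | intermediate
5 | 1,3-dimethoxy-5-[2-(2-methoxyphenyl)ethyl]-2-methylbenzene | COc1ccccc1CCc1cc(OC)c(C)c(OC)c1 | intermediate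
6 | benzyltriphenylphosphonium chloride | c1ccccc1C[P+](c1ccccc1)(c1ccccc1)c1ccccc1.[Cl-] | starting material
7 | benzylidenetriphenylphosphorane | c1ccccc1C=P(c1ccccc1)(c1ccccc1)c1ccccc1 | intermediate (not isolated)
8 | 1,3-dimethoxy-2-methyl-5-(2-phenylethenyl)benzene (E/Z mixture) | COc1cc(C=Cc2ccccc2)cc(OC)c1C | intermediate
9 | 1,3-dimethoxy-2-methyl-5-(2-phenylethyl)benzene | COc1cc(CCc2ccccc2)cc(OC)c1C | intermediate
10 | 2,4-dimethoxy-3-methyl-6-(2-phenylethyl)phenol | COc1cc(CCc2ccccc2)c(O)c(OC)c1C | intermediate (not isolated)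
11 | 2-methoxy-3-methyl-6-(2-phenylethyl)cyclohexa-2,5-diene-1,4-dione | COC1=C(C)C(=O)C=C(CCc2ccccc2)C1=O | intermediate
12 | 5-{2,4-dimethoxy-3-methyl-6-[2-(2-methoxyphenyl)ethyl]phenyl}-2-methoxy-3-methyl-6-(2-phenylethyl)benzene-1,4-diol | COc1cc(CCc2ccccc2OC)c(-c2c(O)c(C)c(OC)c(O)c2CCc2ccccc2)c(OC)c1C | intermediate
13 | 5-{2,4-dimethoxy-3-methyl-6-[2-(2-methoxyphenyl)ethyl]phenyl}-2-methoxy-3-methyl-6-(2-phenylethyl)cyclohexa-2,5-diene-1,4-dione | COC1=C(C)C(=O)C(c2c(OC)c(C)c(OC)cc2CCc2ccccc2OC)=C(CCc2ccccc2)C1=O | intermediate (not isolated)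
14 | 5-{5-hydroxy-2,4-dimethoxy-3-methyl-6-[2-(2-methoxyphenyl)ethyl]phenyl}-2-methoxy-3-methyl-6-(2-phenylethyl)cyclohexa-2,5-diene-1,4-dione | COC1=C(C)C(=O)C(c2c(OC)c(C)c(OC)c(O)c2CCc2ccccc2OC)=C(CCc2ccccc2)C1=O | intermediate (not isolated)
15 | 2-methoxy-5-[4-methoxy-5-methyl-3,6-dioxo-2-(2-phenylethyl)cyclohexa-1,4-dien-1-yl]-3-methyl-6-[2-(2-methoxyphenyl)ethyl]cyclohexa-2,5-diene-1,4-dione | COc1ccccc1CCC1=C(C2=C(CCc3ccccc3)C(=O)C(OC)=C(C)C2=O)C(=O)C(C)=C(OC)C1=O | intermediate
16 | disodium salt of the target (bis-enolate) | COc1ccccc1CCC1=C(C2=C(CCc3ccccc3)C(=O)C([O-])=C(C)C2=O)C(=O)C(C)=C([O-])C1=O.[Na+].[Na+] | intermediate (not isolated)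
17 | 2-hydroxy-5-[4-hydroxy-5-methyl-3,6-dioxo-2-(2-phenylethyl)cyclohexa-1,4-dien-1-yl]-3-methyl-6-[2-(2-methoxyphenyl)ethyl]cyclohexa-2,5-diene-1,4-dione (CNP0202346.0) | COc1ccccc1CCC1=C(C2=C(CCc3ccccc3)C(=O)C(O)=C(C)C2=O)C(=O)C(C)=C(O)C1=O | target

**Step count and risks**

Total step count: 8. Longest linear sequence: 6 steps (steps 3, 4, 5, 6, 7 and 8).

The three steps most likely to fail:

1. Step 6 (key step). Bond formation between two carbons that each carry two ortho substituents may be slow. Redox exchange between hydroquinone 12 and quinone 11 may also feed homo-coupling of the quinone half. The fallback is a Suzuki-Miyaura cross-coupling that sets out from 11 and 5 and comes back to the route at arylquinone 13, which is then isolated and submitted to the conditions of step 7. Quinone 11 is brominated at C5 (Br2, CHCl3, 0 °C; then Et3N) to 2-bromo-5-methoxy-6-methyl-3-(2-phenylethyl)cyclohexa-2,5-diene-1,4-dione F1. Arene 5 is monobrominated at one of its two equivalent ring positions (NBS, MeCN, 0 °C) to 1-bromo-2,4-dimethoxy-3-methyl-6-[2-(2-methoxyphenyl)ethyl]benzene F2. Bromine-lithium exchange and borylation (n-BuLi, THF, −78 °C; B(OiPr)3; aq. HCl) convert F2 into {2,4-dimethoxy-3-methyl-6-[2-(2-methoxyphenyl)ethyl]phenyl}boronic acid F3. Coupling of F1 with F3 (Pd2(dba)3, 2-dicyclohexylphosphino-2',6'-dimethoxybiphenyl, K3PO4, toluene/H2O, 80 °C) should give 13.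

2. Step 7. Hydroxylation of the last, hindered C-H of ring A in the biaryl may be incomplete, may compete with attack on the anisole ring, or may run on to over-oxidation. The fallback installs this oxygen before the union; it sets out from 5 (and uses 11) and comes back at 15. Vilsmeier-Haack formylation of 5 (POCl3, DMF, 0 to 60 °C; aq. NaOAc) should give 2,4-dimethoxy-3-methyl-6-[2-(2-methoxyphenyl)ethyl]benzaldehyde F4. Baeyer-Villiger (Dakin-type) oxidation and formate methanolysis (mCPBA, CH2Cl2; K2CO3, MeOH) give 2,4-dimethoxy-3-methyl-6-[2-(2-methoxyphenyl)ethyl]phenol F5. Its one remaining ring C-H is coupled with 11 under the conditions of step 6 to give 5-{5-hydroxy-2,4-dimethoxy-3-methyl-6-[2-(2-methoxyphenyl)ethyl]phenyl}-2-methoxy-3-methyl-6-(2-phenylethyl)benzene-1,4-diol F6. Oxidation of the hydroquinone ring and the p-methoxyphenol ring of F6 (PhI(OAc)2, MeCN/H2O, 0 °C) should give 15.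

3. Step 5. The direct arene-to-quinone oxidation may stall at low conversion or run on to hydroxylated or ring-cleaved material. The fallback sets out from 9 and comes back at 11. Vilsmeier-Haack formylation of 9 (POCl3, DMF; aq. NaOAc) should give 2,4-dimethoxy-3-methyl-6-(2-phenylethyl)benzaldehyde F7. Baeyer-Villiger oxidation and methanolysis (mCPBA, CH2Cl2; K2CO3, MeOH) give phenol 10, now isolated. Oxidation of this p-methoxyphenol (PhI(OAc)2, MeCN/H2O, 0 °C) should give 11.

Further compounds
F1 | step 6 | 2-bromo-5-methoxy-6-methyl-3-(2-phenylethyl)cyclohexa-2,5-diene-1,4-dione | COC1=C(C)C(=O)C(Br)=C(CCc2ccccc2)C1=O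
F2 | step 6 | 1-bromo-2,4-dimethoxy-3-methyl-6-[2-(2-methoxyphenyl)ethyl]benzene | COc1ccccc1CCc1cc(OC)c(C)c(OC)c1Br
F3 | step 6 | {2,4-dimethoxy-3-methyl-6-[2-(2-methoxyphenyl)ethyl]phenyl}boronic acid | COc1ccccc1CCc1cc(OC)c(C)c(OC)c1B(O)O
F4 | step 7 | 2,4-dimethoxy-3-methyl-6-[2-(2-methoxyphenyl)ethyl]benzaldehyde | COc1ccccc1CCc1cc(OC)c(C)c(OC)c1C=O
F5 | step 7 | 2,4-dimethoxy-3-methyl-6-[2-(2-methoxyphenyl)ethyl]phenol | COc1ccccc1CCc1cc(OC)c(C)c(OC)c1O
F6 | step 7 | 5-{5-hydroxy-2,4-dimethoxy-3-methyl-6-[2-(2-methoxyphenyl)ethyl]phenyl}-2-methoxy-3-methyl-6-(2-phenylethyl)benzene-1,4-diol | COc1ccccc1CCc1c(O)c(OC)c(C)c(OC)c1-c1c(O)c(C)c(OC)c(O)c1CCc1ccccc1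
F7 | step 5 | 2,4-dimethoxy-3-methyl-6-(2-phenylethyl)benzaldehyde | COc1cc(CCc2ccccc2)c(C=O)c(OC)c1C
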